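The indole is cut at C2=C3, the one bond of pyrrole ring B that still behaves as an alkene, so ring B is closed last by olefin metathesis on a fully dressed benzene ring A. Regiochemistry is settled first: with a formyl carbon on the future C3a, the amino nitrogen and the C6 methoxy group both send bromine to C5 and C7. The key step joins a styrene CH to an enamide CH, expels propene and gives the aromatic N-tosylindole in one operation. Its precursor is an N-tosyl-N-(prop-1-enyl)aniline carrying an ortho vinyl group, both bromines and the methoxy group. Detosylation and C3 bromination finish the route.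

Key step: step 6

Remark: 8 is drawn as the E enamide. Any Z isomer from step 5 is carried along because both geometries give the same indole, and the hindered N–aryl axis of 7 and 8 is left unspecified because it disappears on ring closure.

Step 1
Reactants: 1 2-amino-4-methoxybenzaldehyde
Product: 3 2-amino-3,5-dibromo-4-methoxybenzaldehyde, via 2-amino-5-bromo-4-methoxybenzaldehyde 2 (not isolated)
Conditions: NBS (2.05 equiv), MeCN, 0 °C to rt, dark
Reagents that add atoms: N-bromosuccinimide, O=C1CCC(=O)N1Br
Why: Electrophilic aromatic bromination should stop cleanly at the dibromide because the amino group (ortho/para), the methoxy group (ortho) and the formyl group (meta) all point to C3 and C5, the remaining C6–H is meta to both donors, and the carbon substituent at C1 blocks the third activated site without being open to ipso exchange.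

Step 2
Reactants: 3 2-amino-3,5-dibromo-4-methoxybenzaldehyde
Product: 4 2,4-dibromo-3-methoxy-6-vinylaniline
Conditions: MePPh3Br (2.5 equiv), KOt-Bu (2.4 equiv), THF, 0 °C to rt
Reagents that add atoms: methyltriphenylphosphonium bromide, C[P+](c1ccccc1)(c1ccccc1)c1ccccc1.[Br-]
Why: Wittig methylenation with the non-stabilised ylide is fast even on this donor-deactivated aldehyde, the excess ylide absorbs any reversible N–H deprotonation, keeping the base just short of the phosphonium salt leaves no free alkoxide, and a metal-free olefination cannot touch the two C–Br bonds.

Step 3
Reactants: 4 2,4-dibromo-3-methoxy-6-vinylaniline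
Product: 5 N-(2,4-dibromo-3-methoxy-6-vinylphenyl)-4-methylbenzenesulfonamide
Conditions: TsCl (1.5 equiv), DMAP (0.1 equiv), pyridine, 70 °C
Reagents that add atoms: 4-toluenesulfonyl chloride, Cc1ccc(cc1)S(=O)(=O)Cl
Why: N-Sulfonylation of a primary aniline, where heat and nucleophilic catalysis by DMAP should make up for the weak, doubly ortho-flanked nitrogen, and the same crowding together with the weak base should hold the reaction at the monosulfonamide.

Step 4
Reactants: 5 N-(2,4-dibromo-3-methoxy-6-vinylphenyl)-4-methylbenzenesulfonamide; 6 allyl bromide
Product: 7 N-allyl-N-(2,4-dibromo-3-methoxy-6-vinylphenyl)-4-methylbenzenesulfonamide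
Conditions: K2CO3 (2 equiv), DMF, rt to 50 °C
Reagents that add atoms: none
Why: SN2 N-alkylation of the acidic sulfonamide, whose carbonate-generated anion is a good nucleophile for an unhindered allylic bromide even next to two ortho substituents, and which has only one N–H so that over-alkylation is impossible.

Step 5
Reactants: 7 N-allyl-N-(2,4-dibromo-3-methoxy-6-vinylphenyl)-4-methylbenzenesulfonamide
Product: 8 N-(2,4-dibromo-3-methoxy-6-vinylphenyl)-4-methyl-N-[(E)-prop-1-enyl]benzenesulfonamide
Conditions: RuHCl(CO)(PPh3)3 (5 mol %), toluene, 100 °C, Ar; chromatography to remove ruthenium and phosphine residues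
Reagents that add atoms: none
Why: Ruthenium-hydride-catalysed allyl-to-propenyl isomerisation (hydrometalation then β-hydride elimination) moves the terminal alkene into conjugation with nitrogen, the thermodynamic sink, while the styrene has no allylic hydrogen to shift, this hydride complex does not promote metathesis, and full conversion matters because leftover 7 would later close to a six-membered ring.

Step 6
Reactants: 8 N-(2,4-dibromo-3-methoxy-6-vinylphenyl)-4-methyl-N-[(E)-prop-1-enyl]benzenesulfonamide
Product: 9 5,7-dibromo-6-methoxy-1-tosyl-1H-indole
Conditions: (H2IMes)(PCy3)Cl2Ru=CHPh (second-generation Grubbs catalyst, 5 mol %, a second 5 mol % if conversion stalls), toluene (0.01 M), 80 °C, Ar sparge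
Reagents that add atoms: none
Why: This is an enamide–styrene ring-closing olefin metathesis, the known way from N-sulfonyl-N-(prop-1-enyl)-2-vinylanilines to N-sulfonylindoles, applied here to a more crowded member of the class. The ruthenium carbene exchanges with the terminal CH2 of the styrene and so sits on the future C3, adds across the enamide C=C of the same molecule in a [2+2] step, and the ruthenacyclobutane opens the other way to give C2=C3 and a Ru=CHCH3 carrier, which releases propene when it loads the next styrene. Ring B, five-membered, is closed by metathesis between two sp2 CH carbons that ring A and N1 hold ortho to each other, and because the ring is aromatic the moment it forms the closure cannot revert. No stereocentre arises, and E and Z enamide give the same product. The step needs initiation at the styrene instead of the enamide and cyclisation instead of intermolecular metathesis: the terminal, unhindered vinyl group set against an internal alkene, the electron-poor sulfonylated nitrogen that disfavours a dormant nitrogen-stabilised carbene, the three-atom tether and the 0.01 M dilution provide both. The C–Br bonds and the methyl ether do not react with the carbene, and argon sparging strips propene from the hot solution.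

Step 7
Reactants: 9 5,7-dibromo-6-methoxy-1-tosyl-1H-indole
Product: 10 5,7-dibromo-6-methoxy-1H-indole
Conditions: Cs2CO3 (3 equiv), THF/MeOH (2:1), rt
Reagents that add atoms: none
Why: Base-mediated methanolysis of an N-sulfonylindole, in which methoxide attacks sulfur and expels the indolide, should be easy here because two bromines stabilise the leaving anion and loss of the sulfonyl group relieves its clash with the C7 bromine, while carbonate only shuttles protons and the aryl bromides and the ether are inert.

Step 8
Reactants: 10 5,7-dibromo-6-methoxy-1H-indole
Product: 11 3,5,7-tribromo-6-methoxy-1H-indole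
Conditions: NBS (1.0 equiv), DMF, 0 °C, dark
Reagents that add atoms: N-bromosuccinimide, O=C1CCC(=O)N1Br
Why: Electrophilic aromatic substitution of a free indole goes to C3, the enamine-like β-carbon of ring B, and with one equivalent of NBS at low temperature it should stop there because ring A offers only C4–H, which is meta to the methoxy group and flanked by C5–Br.

Compound list
1 | 2-amino-4-methoxybenzaldehyde | COc1ccc(C=O)c(N)c1 | starting material
2 | 2-amino-5-bromo-4-methoxybenzaldehyde | COc1c(Br)cc(C=O)c(N)c1 | intermediate
3 | 2-amino-3,5-dibromo-4-methoxybenzaldehyde | COc1c(Br)cc(C=O)c(N)c1Br | intermediate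
4 | 2,4-dibromo-3-methoxy-6-vinylaniline | COc1c(Br)cc(C=C)c(N)c1Br | intermediate
5 | N-(2,4-dibromo-3-methoxy-6-vinylphenyl)-4-methylbenzenesulfonamide | COc1c(Br)cc(C=C)c(NS(=O)(=O)c2ccc(C)cc2)c1Br | intermediate
6 | allyl bromide | C=CCBr | starting material
7 | N-allyl-N-(2,4-dibromo-3-methoxy-6-vinylphenyl)-4-methylbenzenesulfonamide | COc1c(Br)cc(C=C)c(N(CC=C)S(=O)(=O)c2ccc(C)cc2)c1Br | intermediate
8 | N-(2,4-dibromo-3-methoxy-6-vinylphenyl)-4-methyl-N-[(E)-prop-1-enyl]benzenesulfonamide | COc1c(Br)cc(C=C)c(N(/C=C/C)S(=O)(=O)c2ccc(C)cc2)c1Br | intermediate
9 | 5,7-dibromo-6-methoxy-1-tosyl-1H-indole | COc1c(Br)cc2ccn(S(=O)(=O)c3ccc(C)cc3)c2c1Br | intermediate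
10 | 5,7-dibromo-6-methoxy-1H-indole | COc1c(Br)cc2cc[nH]c2c1Br | intermediate
11 | 3,5,7-tribromo-6-methoxy-1H-indole | COc1c(Br)cc2c(Br)c[nH]c2c1Br | target

Total step count: 8. Longest linear sequence: 8.

Steps most likely to fail

Step 6, ring-closing metathesis.
- **Risk:** The closure may stall. The two ortho substituents hold the sulfonamide plane perpendicular to ring A, and turning the N–CH= unit into that plane presses the sulfonyl group against the C7 bromine. Catalyst decay and intermolecular self-metathesis of the styrene can then outrun cyclisation.
- **Fallback:** It sets out from 5 and comes back at 9 by a Hegedus indole synthesis: PdCl2(MeCN)2 (10 mol %), 1,4-benzoquinone (1.1 equiv), LiCl, THF, reflux. Divalent palladium binds the vinyl group, the sulfonamide nitrogen adds to its terminal carbon, and β-hydride elimination sets up the C2=C3 bond. Benzoquinone reoxidises zerovalent palladium before it can insert into a C–Br bond. This detour forms N1–C2 instead of C2=C3, skips 7 and 8, and needs no new compound (F0).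

Step 3, N-tosylation.
- **Risk:** Sulfonylation may be sluggish because the nitrogen is weakly nucleophilic and flanked on both sides. Forcing it may carry part of the material on to a second sulfonylation, which leaves mixtures.
- **Fallback:** It sets out from 4 and comes back at 5 by over-sulfonylating on purpose and then trimming. NaH (3 equiv) and TsCl (2.5 equiv) in THF, 0 to 50 °C, should drive the anilide fully to N-(2,4-dibromo-3-methoxy-6-vinylphenyl)-4-methyl-N-tosylbenzenesulfonamide F1. K2CO3 in MeOH/THF then removes one sulfonyl group. The sulfonimide is an activated sulfonyl donor, whereas the sulfonamide anion formed resists further methanolysis.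

Step 8, C3 bromination.
- **Risk:** The free indole may brominate further at C2. The N–H 3-bromoindole may also degrade through acid- or light-induced decomposition during reaction and work-up.
- **Fallback:** It sets out from 9 and comes back at 11 by reversing the last two operations. Br2 (1.05 equiv) in CH2Cl2 at 0 °C should brominate the sulfonyl-tempered ring B once, at C3, to give 3,5,7-tribromo-6-methoxy-1-tosyl-1H-indole F2. Cs2CO3 in THF/MeOH at rt then releases the target, so the sensitive N–H bromoindole appears only under mild basic conditions.

Further compounds
F0 | step 6 | none | none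
F1 | step 3 | N-(2,4-dibromo-3-methoxy-6-vinylphenyl)-4-methyl-N-tosylbenzenesulfonamide | COc1c(Br)cc(C=C)c(N(S(=O)(=O)c2ccc(C)cc2)S(=O)(=O)c2ccc(C)cc2)c1Br
F2 | step 8 | 3,5,7-tribromo-6-methoxy-1-tosyl-1H-indole | COc1c(Br)cc2c(Br)cn(S(=O)(=O)c3ccc(C)cc3)c2c1Br
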